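Cuts: the C40 polyene is divided at C11=C12 and C11′=C12′ (two Wittig olefinations around the C10 dialdehyde). The furanoid C15 piece is opened at O–C8, traced back over C8–H/C6–O (hydride SN2′ on an alkynyl oxirane), and cut at C8–C9 (Sonogashira) and C7≡C8 (aldehyde homologation).
Feature (carotenoid numbering): the five-membered ring O–C5–C6=C7–C8 is fused to the cyclohexane along C5–C6 and bears the polyene at C8. It is an isomer of a C5 tertiary carbinol beside a C6=C7=C8 allene exocyclic to the six-membered ring, so forming O–C8 is a pure isomerisation.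
Forward order: the cyclohexane is bought, then oxirane, alkyne, enyne and allene are built on it. The dihydrofuran is the only ring closed, and the chain is joined C15 + C10 to C25, then C25 + furanoid C15 to C40.
Stereochemistry: C5 comes from a Sharpless epoxidation with D-(−)-tartrate, the allene axis from the oxirane by anti hydride delivery, C8 from that axis, and C6′ from (R)-α-ionone. Alkene geometry comes from syn hydrozirconation and thermally equilibrating Wittig steps.
Design choices: a hydroxyl-directed epoxidation is used because the hindered tetrasubstituted ring alkene offers no reliable reagent-controlled facial bias. A copper hydride is used because an aluminium hydride bound to the oxirane oxygen is expected to pass hydride on syn, which would lead to the C8 epimer.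

Key step: step 9

Remark: carotenoid numbering is used for all fragments; in the SMILES of the two allenes the axis descriptor is read over the ligand order C5, C1, H, C9.
Remark: (R)-α-ionone and the all-E C10 dialdehyde are taken as purchasable single isomers.

Step 1
Reactants: 1 β-cyclocitral (2,6,6-trimethylcyclohex-1-ene-1-carbaldehyde)
Product: 2 β-cyclogeraniol [(2,6,6-trimethylcyclohex-1-en-1-yl)methanol]
Conditions: NaBH4, MeOH, 0 °C
Reagents that add atoms: none
Why: Borohydride 1,2-reduction of the hindered enal should give the primary allylic alcohol needed for a directed epoxidation; no stereocentre is formed.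

Step 2
Reactants: 2 β-cyclogeraniol
Product: 3 [(1R,6R)-2,2,6-trimethyl-7-oxabicyclo[4.1.0]heptan-1-yl]methanol (5R,6R-epoxy alcohol)
Conditions: Ti(OiPr)4 (10 mol%), D-(−)-diisopropyl tartrate (13 mol%), tBuOOH, 4 Å MS, CH2Cl2, −20 °C
Reagents that add atoms: tert-butyl hydroperoxide, CC(C)(C)OO
Why: In this Sharpless asymmetric epoxidation the titanium tartrate binds the C7 hydroxyl and, with the D-(−)-ester, should deliver oxygen to the face that makes C5 and C6 both R (the mirror sense of L-(+)-tartrate turning geraniol into its 2S,3S epoxide), the two centres being set together because the oxirane is cis-fused.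

Step 3
Reactants: 3 (5R,6R)-epoxy alcohol
Product: 4 (1S,6R)-2,2,6-trimethyl-7-oxabicyclo[4.1.0]heptane-1-carbaldehyde (epoxy aldehyde; same spatial arrangement, the C6 descriptor changes by priority only)
Conditions: Pr4N[RuO4] (5 mol%), N-methylmorpholine N-oxide, 4 Å MS, CH2Cl2, rt
Reagents that add atoms: none
Why: The Ley–Griffith oxidation is neutral, so the acid-labile tetrasubstituted oxirane should survive, and the aldehyde has no α-hydrogen through which C6 could epimerise.

Step 4
Reactants: 4 epoxy aldehyde
Product: 5 (1R,6R)-1-ethynyl-2,2,6-trimethyl-7-oxabicyclo[4.1.0]heptane (terminal alkynyl oxirane)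
Conditions: dimethyl (1-diazo-2-oxopropyl)phosphonate, K2CO3, MeOH, 0 °C → rt
Reagents that add atoms: dimethyl (1-diazo-2-oxopropyl)phosphonate, COP(=O)(OC)C(=[N+]=[N-])C(C)=O
Why: In the Ohira–Bestmann homologation the diazomethylphosphonate anion freed by methanolysis adds to the non-enolisable aldehyde, and phosphate loss, N2 loss and a 1,2-hydrogen shift give the alkyne (C8) without touching C5 or C6.

Step 5
Reactants: 6 but-2-yn-1-ol
Product: 7 (but-2-yn-1-yloxy)(tert-butyl)dimethylsilane
Conditions: TBSCl, imidazole, CH2Cl2, rt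
Reagents that add atoms: tert-butyldimethylsilyl chloride, CC(C)(C)[Si](C)(C)Cl
Why: Standard silylation masks the hydroxyl that would otherwise consume zirconium hydride, copper hydride and silane later on.

Step 6
Reactants: 7 butynyl TBS ether
Product: 9 tert-butyl{[(2E)-3-iodobut-2-en-1-yl]oxy}dimethylsilane, via vinylzirconocene 8 (not isolated)
Conditions: Cp2Zr(H)Cl (1.5 equiv), THF, rt → 40 °C; then I2, −20 °C
Reagents that add atoms: iodine, [I][I]
Why: Hydrozirconation with the Schwartz reagent is a syn addition that, with excess reagent, equilibrates zirconium to the methyl-bearing carbon, and iodinolysis with retention should give the E iodide, which fixes the C9=C10 geometry.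

Step 7
Reactants: 5 terminal alkynyl oxirane; 9 (E)-alkenyl iodide
Product: 10 (1R,6R)-1-[(3E)-5-(tert-butyldimethylsilyloxy)-3-methylpent-3-en-1-yn-1-yl]-2,2,6-trimethyl-7-oxabicyclo[4.1.0]heptane (C15 enynyl oxirane)
Conditions: PdCl2(PPh3)2 (3 mol%), CuI (6 mol%), Et3N, THF, rt
Reagents that add atoms: none
Why: Sonogashira coupling forms C8–C9 with retention of the alkene geometry, and the hindered tetrasubstituted oxirane should be slow to ionise towards zerovalent palladium at room temperature.

Step 8
Reactants: 10 C15 enynyl oxirane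
Product: 12 (1R)-2-[(3E)-5-(tert-butyldimethylsilyloxy)-3-methylpenta-1,3-dien-1-ylidene]-1,3,3-trimethylcyclohexan-1-ol with allene axis S (5R α-hydroxy vinylallene), via allenyl silyl ether 11 (not isolated)
Conditions: (IMes)CuCl (5 mol%; IMes = 1,3-dimesitylimidazol-2-ylidene), NaOtBu (5 mol%), (EtO)2MeSiH (1.5 equiv), toluene, 0 °C → rt; then K2CO3 (cat.), MeOH, rt
Reagents that add atoms: none
Why: In this copper hydride SN2′ reduction of a propargyl oxirane, syn hydrocupration (H to C8, Cu to C7) and anti β-elimination of C6–O put the new C8–H opposite the departing oxygen, so C9 ends on the oxygen face and therefore anti to the C5 methyl once the hydroxyl lies in the allene plane (axis S, centre-to-axis transfer), C5 keeping its C–O bond.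

Step 9
Reactants: 12 (5R, axis S) α-hydroxy vinylallene
Product: 13 tert-butyl{[(2E)-3-[(2R,7aR)-4,4,7a-trimethyl-2,4,5,6,7,7a-hexahydro-1-benzofuran-2-yl]but-2-en-1-yl]oxy}dimethylsilane ((5R,8R) furanoid C15 silyl ether)
Conditions: Ph3PAuNTf2 (2 mol%), THF, −20 → 0 °C, dark; Et3N quench
Reagents that add atoms: none
Why: The Ph3PAu cation (monovalent gold) binds the C7=C8 π bond, whose lobes lie in the plane through C1, C6 and C5, on the side facing C1; after a ring flip that places the C5 hydroxyl pseudo-equatorially in that plane, oxygen adds to C8 anti to gold, and proton transfer to C7 of the resulting vinylgold (protodeauration) releases 13 and the catalyst. The closest known reaction type is the gold-catalysed cycloisomerisation of α-hydroxyallenes to 2,5-dihydrofurans, which passes the allene axis on to the new centre. The single ring formed, O–C5–C6–C7–C8, closes in the 5-endo-trig mode and leaves C6=C7 as the ring alkene. C8 is controlled by the axis alone: H and C9 stay below and above the nascent ring, and because C9 stands on the face opposite the pseudo-axial C5 methyl, C8 should become R. The step needs oxygen attack to be faster than gold-induced flattening of the allene to a vinyl-stabilised allyl cation and faster than Nazarov-type closure of the vinylallene; the hydroxyl sits in 1,4-relation to C8, THF and low temperature temper the Lewis acidity, and the carbocyclisation would have to bond C10 to C6, which is flanked by two quaternary carbons. No Brønsted acid is added and the amine quench removes the catalyst, so the doubly allylic C8–O bond should not ionise and epimerise.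

Step 10
Reactants: 13 (5R,8R) furanoid C15 silyl ether
Product: 14 (2E)-3-[(2R,7aR)-4,4,7a-trimethyl-2,4,5,6,7,7a-hexahydro-1-benzofuran-2-yl]but-2-en-1-ol (furanoid C15 alcohol)
Conditions: Bu4NF, THF, 0 °C
Reagents that add atoms: none
Why: Fluoride desilylation works under mildly basic conditions, to which the dihydrofuran and its C8 centre are inert.

Step 11
Reactants: 14 furanoid C15 alcohol
Product: 16 {(2E)-3-[(2R,7aR)-4,4,7a-trimethyl-2,4,5,6,7,7a-hexahydro-1-benzofuran-2-yl]but-2-en-1-yl}triphenylphosphonium bromide, via allylic bromide 15 (not isolated)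
Conditions: CBr4 (1.1 equiv), PPh3 (2.3 equiv), solid NaHCO3, CH2Cl2, −20 °C → rt
Reagents that add atoms: carbon tetrabromide, BrC(Br)(Br)Br; triphenylphosphine, c1ccc(cc1)P(c1ccccc1)c1ccccc1
Why: The Appel reaction turns the primary allylic alcohol into the bromide without free acid, and the excess phosphine quaternises it by SN2 in the same flask, so the acid route to Wittig salts, which would scramble C8, is avoided.

Step 12
Reactants: 17 (R)-α-ionone
Product: 18 (1E)-3-methyl-1-[(1R)-2,6,6-trimethylcyclohex-2-en-1-yl]penta-1,4-dien-3-ol (vinyl-α-ionol, both carbinol epimers)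
Conditions: CH2=CHMgBr, THF, −20 → 0 °C; aq. NH4Cl
Reagents that add atoms: vinylmagnesium bromide, C=C[Mg]Br
Why: Grignard 1,2-addition to the enone adds C10′ and C11′; the new carbinol centre need not be controlled because it is lost in the next step, and C6′ is not touched at low temperature.

Step 13
Reactants: 18 vinyl-α-ionol
Product: 19 {(2E,4E)-3-methyl-5-[(1R)-2,6,6-trimethylcyclohex-2-en-1-yl]penta-2,4-dien-1-yl}triphenylphosphonium bromide (α-C15 Wittig salt)
Conditions: PPh3·HBr, MeOH, rt; crystallisation
Reagents that add atoms: triphenylphosphine hydrobromide, [Br-].[PH+](c1ccccc1)(c1ccccc1)c1ccccc1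
Why: Ionisation of the tertiary bis-allylic alcohol and capture of the pentadienyl cation by phosphine at its primary end (allylic transposition, the standard entry to C15 Wittig salts) should give the conjugated 9′E salt, C6′ lying outside the cation.

Step 14
Reactants: 19 α-C15 Wittig salt; 20 (2E,4E,6E)-2,7-dimethylocta-2,4,6-trienedial (C10 dialdehyde, 2 equiv)
Product: 22 (6R)-12′-apo-ε-caroten-12′-al (all-E C25 aldehyde; its formyl carbon is C12 of the target), via ylide 21 (not isolated)
Conditions: 1,2-epoxybutane, EtOH, reflux, Ar; crystallisation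
Reagents that add atoms: none
Why: This Wittig olefination forms C11′=C12′; excess dialdehyde and the lower electrophilicity of the longer polyenal favour mono-olefination, the hindered Z isomer should revert to E on heating, and the near-neutral medium spares C6′.

Step 15
Reactants: 16 furanoid C15 phosphonium bromide; 22 C25 aldehyde
Product: 24 (5R,8R,6′R)-5,8-epoxy-5,8-dihydro-β,ε-carotene (target), via ylide 23 (not isolated)
Conditions: 1,2-epoxybutane, EtOH, reflux, Ar, dark; all-E isomer by crystallisation
Reagents that add atoms: none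
Why: This Wittig olefination forms C11=C12; bromide-opened epoxybutane supplies only a trace of alkoxide, so C8 and C6′ should persist, and the sterically hindered 11Z isomer should equilibrate thermally to the all-E chain.

Compound list
1 | β-cyclocitral | CC1=C(C=O)C(C)(C)CCC1 | starting material
2 | β-cyclogeraniol | CC1=C(CO)C(C)(C)CCC1 | intermediate
3 | [(1R,6R)-2,2,6-trimethyl-7-oxabicyclo[4.1.0]heptan-1-yl]methanol | CC1(C)CCC[C@@]2(C)O[C@@]12CO | intermediate
4 | (1S,6R)-2,2,6-trimethyl-7-oxabicyclo[4.1.0]heptane-1-carbaldehyde | CC1(C)CCC[C@@]2(C)O[C@@]12C=O | intermediate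
5 | (1R,6R)-1-ethynyl-2,2,6-trimethyl-7-oxabicyclo[4.1.0]heptane | CC1(C)CCC[C@@]2(C)O[C@@]12C#C | intermediate
6 | but-2-yn-1-ol | CC#CCO | starting material
7 | (but-2-yn-1-yloxy)(tert-butyl)dimethylsilane | CC#CCO[Si](C)(C)C(C)(C)C | intermediate
8 | chloro[(2E)-4-(tert-butyldimethylsilyloxy)but-2-en-2-yl]zirconocene (cyclopentadienyl rings drawn σ-bonded) | Cl[Zr](C1C=CC=C1)(C1C=CC=C1)/C(C)=C/CO[Si](C)(C)C(C)(C)C | intermediate (not isolated)
9 | tert-butyl{[(2E)-3-iodobut-2-en-1-yl]oxy}dimethylsilane | [I]/C(C)=C/CO[Si](C)(C)C(C)(C)C | intermediate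
10 | (1R,6R)-1-[(3E)-5-(tert-butyldimethylsilyloxy)-3-methylpent-3-en-1-yn-1-yl]-2,2,6-trimethyl-7-oxabicyclo[4.1.0]heptane | CC1(C)CCC[C@@]2(C)O[C@@]12C#C/C(C)=C/CO[Si](C)(C)C(C)(C)C | intermediate
11 | diethoxy(methyl)silyl ether of 12 (5R, axis S) | CC1(C)CCC[C@@](C)(O[Si](C)(OCC)OCC)C1=[C@@]=CC(/C)=C/CO[Si](C)(C)C(C)(C)C | intermediate (not isolated)
12 | (1R)-2-[(3E)-5-(tert-butyldimethylsilyloxy)-3-methylpenta-1,3-dien-1-ylidene]-1,3,3-trimethylcyclohexan-1-ol, allene axis S | CC1(C)CCC[C@@](C)(O)C1=[C@@]=CC(/C)=C/CO[Si](C)(C)C(C)(C)C | intermediate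
13 | (5R,8R) furanoid C15 silyl ether, (2R,7aR) in benzofuran numbering | CC(C)(C)[Si](C)(C)OC/C=C(\C)[C@H]1C=C2C(C)(C)CCC[C@@]2(C)O1 | intermediate
14 | (2E)-3-[(2R,7aR)-4,4,7a-trimethyl-2,4,5,6,7,7a-hexahydro-1-benzofuran-2-yl]but-2-en-1-ol | OC/C=C(\C)[C@H]1C=C2C(C)(C)CCC[C@@]2(C)O1 | intermediate
15 | (2R,7aR)-2-[(2E)-4-bromobut-2-en-2-yl]-4,4,7a-trimethyl-2,4,5,6,7,7a-hexahydro-1-benzofuran | BrC/C=C(\C)[C@H]1C=C2C(C)(C)CCC[C@@]2(C)O1 | intermediate (not isolated)
16 | (5R,8R) furanoid C15 triphenylphosphonium bromide | c1ccccc1[P+](c1ccccc1)(c1ccccc1)C/C=C(\C)[C@H]1C=C2C(C)(C)CCC[C@@]2(C)O1.[Br-] | intermediate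
17 | (R)-α-ionone | CC1=CCCC(C)(C)[C@H]1/C=C/C(C)=O | starting material
18 | (6R)-vinyl-α-ionol, carbinol epimers | CC1=CCCC(C)(C)[C@H]1/C=C/C(C)(O)C=C | intermediate
19 | (6R,7E,9E)-α-ionylideneethyl triphenylphosphonium bromide | CC1=CCCC(C)(C)[C@H]1/C=C/C(C)=C/C[P+](c1ccccc1)(c1ccccc1)c1ccccc1.[Br-] | intermediate
20 | (2E,4E,6E)-2,7-dimethylocta-2,4,6-trienedial | O=C/C(C)=C/C=C/C=C(\C)C=O | starting material
21 | ylide of 19 | CC1=CCCC(C)(C)[C@H]1/C=C/C(C)=C/C=P(c1ccccc1)(c1ccccc1)c1ccccc1 | intermediate (not isolated)
22 | (6R)-12′-apo-ε-caroten-12′-al, all-E | CC1=CCCC(C)(C)[C@H]1/C=C/C(C)=C/C=C/C(C)=C/C=C/C=C(C)/C=O | intermediate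
23 | ylide of 16 | c1ccccc1P(c1ccccc1)(c1ccccc1)=C/C=C(\C)[C@H]1C=C2C(C)(C)CCC[C@@]2(C)O1 | intermediate (not isolated)
24 | (5R,8R,6′R)-5,8-epoxy-5,8-dihydro-β,ε-carotene | CC1=CCCC(C)(C)[C@H]1/C=C/C(C)=C/C=C/C(C)=C/C=C/C=C(C)/C=C/C=C(\C)[C@H]1C=C2C(C)(C)CCC[C@@]2(C)O1 | target

Total step count: 15.
Longest linear sequence: 10 steps (1, 2, 3, 4, 7, 8, 9, 10, 11, 15).

Steps most likely to fail

**1. Step 9.**
- The gold-bound allene may flatten reversibly to a vinyl-stabilised allyl cation and lose the axis information.
- Protodeauration at the crowded C7 may lag, leaving acid in solution.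
- The doubly allylic C8–O bond of the product may ionise and epimerise.

The fallback sets out from 12 and returns at 13 by replacing the π-acid with a halonium ion. Iodoetherification with N-iodosuccinimide (solid NaHCO3, CH2Cl2, −40 °C) engages the same in-plane C7=C8 bond. The hydroxyl closes anti to iodine and should give the (2S,7aR)-3-iodo-2,5-dihydrofuran silyl ether F1. F1 has the same spatial arrangement at C8 as 13; the descriptor changes only because of iodine. Radical hydrodeiodination (Bu3SnH, Et3B/air, toluene, −20 °C) then gives 13. Halogen–metal exchange is avoided because a C7 carbanion would expel the C8 oxygen.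

**2. Step 8.**
- Hydrocupration of the conjugated enyne may take the other regiochemistry and end in semi-reduction.
- The copper may be kept off the hindered face anti to oxygen.
- The vinylallene may be reduced further.

The fallback sets out from 10 and returns at 12 by ionising first and delivering hydride second. The conditions are Pd2(dba)3·CHCl3, PBu3, HCO2H/Et3N, THF, rt. Zerovalent palladium attacks C8 anti to the C6–O bond to give a σ-allenylpalladium formate. Decarboxylation and C–H reductive elimination with retention place hydrogen on the same anti face. No compound outside the list is made (F0).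

**3. Step 15.**
- The allylic ylide carries charge at C9 and may expel the C8 alkoxide by vinylogous β-elimination, opening the dihydrofuran.
- Z-olefin formation at C11=C12 may persist.

The fallback sets out from 14 and 22 and returns at 24 with reversed polarity.
- 14 is oxidised with MnO2 (CH2Cl2, rt) to the furanoid C15 enal F2.
- 22 is reduced (NaBH4, EtOH/THF, 0 °C) to the C25 alcohol F3.
- F3 is converted with PPh3·HBr (MeOH, rt) into the C25 phosphonium bromide F4, so acid meets only the ε half.
- In refluxing EtOH with 1,2-epoxybutane, F4 forms the C25 ylide F5, which olefinates F2 to give 24. No carbanion is ever generated next to C8–O.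

Further compounds
F1 | step 9 | tert-butyl{[(2E)-3-[(2S,7aR)-3-iodo-4,4,7a-trimethyl-2,4,5,6,7,7a-hexahydro-1-benzofuran-2-yl]but-2-en-1-yl]oxy}dimethylsilane | CC(C)(C)[Si](C)(C)OC/C=C(\C)[C@H]1C([I])=C2C(C)(C)CCC[C@@]2(C)O1
F0 | step 8 | none | none
F2 | step 15 | (2E)-3-[(2R,7aR)-4,4,7a-trimethyl-2,4,5,6,7,7a-hexahydro-1-benzofuran-2-yl]but-2-enal | O=C/C=C(\C)[C@H]1C=C2C(C)(C)CCC[C@@]2(C)O1
F3 | step 15 | (6R)-12′-apo-ε-caroten-12′-ol | CC1=CCCC(C)(C)[C@H]1/C=C/C(C)=C/C=C/C(C)=C/C=C/C=C(C)/CO
F4 | step 15 | [(6R)-12′-apo-ε-caroten-12′-yl]triphenylphosphonium bromide | CC1=CCCC(C)(C)[C@H]1/C=C/C(C)=C/C=C/C(C)=C/C=C/C=C(C)/C[P+](c1ccccc1)(c1ccccc1)c1ccccc1.[Br-]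
F5 | step 15 | ylide of F4 | CC1=CCCC(C)(C)[C@H]1/C=C/C(C)=C/C=C/C(C)=C/C=C/C=C(C)/C=P(c1ccccc1)(c1ccccc1)c1ccccc1
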